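**Retrosynthetic overview**
1. 14 ⇒ 13: the oxane ring is closed last by a 6-endo bromoetherification (C–O bond formed, C–Br centre set).
2. 13 ⇒ 11 ⇒ 10: prenyl comes from allyl by cross-metathesis after acetylation; the ring Br/Cl pair comes from a hydroxyl-directed bromochlorination of the cyclohexene (new method).
3. 10 ⇒ 8: reductive allylation of a cis-fused hydroxy lactone (chelation sets the acetate-bearing carbon).
4. 8 ⇒ 5 ⇒ 3 + 4: cis reduction/lactonisation of the anti aldol adduct of a Birch-derived silyl dienol ether and methyl pyruvate.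
5. Ring order: cyclohexene (from m-cresol 1) first, a temporary γ-lactone second, the oxane last.

Assumption: the Ph-pybox antipode that gives the (2S) aldol adduct is written as (R,R); if the sense is the opposite, the (S,S) ligand is used with no other change.

Step 1
Reactants: 1 3-methylphenol (m-cresol)
Product: 2 tert-butyl(dimethyl)(3-methylphenoxy)silane
Conditions: TBSCl, imidazole, DMF, 23 °C
Reagents that add atoms: tert-butyldimethylsilyl chloride, CC(C)(C)[Si](C)(C)Cl
Why: Standard silyl ether formation on a phenol, which makes the arene fit for Birch reduction to an enol silane; no stereocenter.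

Step 2
Reactants: 2 tert-butyl(dimethyl)(3-methylphenoxy)silane
Product: 3 tert-butyl(dimethyl)[(5-methylcyclohexa-1,4-dien-1-yl)oxy]silane
Conditions: Li, NH3 (l), THF, t-BuOH, −78 to −33 °C
Reagents that add atoms: none
Why: Birch reduction keeps the silyloxy- and methyl-bearing carbons sp2, so the skipped diene carries a regiodefined enol silane and the ring alkene already in its final position; no stereocenter.

Step 3
Reactants: 3 tert-butyl(dimethyl)[(5-methylcyclohexa-1,4-dien-1-yl)oxy]silane; 4 methyl pyruvate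
Product: 5 methyl (2S)-2-[(tert-butyldimethylsilyl)oxy]-2-[(1R)-4-methyl-6-oxocyclohex-3-en-1-yl]propanoate
Conditions: Sn(OTf)2 (10 mol %), (R,R)-Ph-pybox (11 mol %), CH2Cl2, −78 °C
Reagents that add atoms: none
Why: Catalytic enantioselective Mukaiyama aldol in which the pyruvate chelates Sn(OTf)2–pybox through both carbonyls and the (E)-configured cyclic enol silane attacks one ketone face in an open, anti-selective transition state, so the tertiary carbinol (S) and the ring α-carbon (R) are set together while the silyl group moves to the tertiary oxygen.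

Step 4
Reactants: 5 methyl (2S)-2-[(tert-butyldimethylsilyl)oxy]-2-[(1R)-4-methyl-6-oxocyclohex-3-en-1-yl]propanoate
Product: 8 (3S,3aS,7aR)-3-hydroxy-3,6-dimethyl-3a,4,7,7a-tetrahydro-1-benzofuran-2(3H)-one, via cis-hydroxy ester 6 (not isolated), via silyl lactone 7 (not isolated)
Conditions: LiBH(s-Bu)3, THF, −78 to 0 °C; then HF·pyridine, MeCN, 23 °C
Reagents that add atoms: none
Why: Steric-approach-controlled ketone reduction in which the bulky trialkylborohydride attacks equatorially to give the axial alkoxide cis to the quaternary side chain (new carbinol R), which lactonises onto the neighbouring ester before HF removes the tertiary silyl ether.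

Step 5
Reactants: 8 (3S,3aS,7aR)-3-hydroxy-3,6-dimethyl-3a,4,7,7a-tetrahydro-1-benzofuran-2(3H)-one
Product: 10 (2S,3S)-2-[(1S,6R)-6-hydroxy-4-methylcyclohex-3-en-1-yl]hex-5-ene-2,3-diol, via lactol 9 (not isolated)
Conditions: i-Bu2AlH, CH2Cl2, −78 °C; then allylMgBr, THF, −78 to 0 °C
Reagents that add atoms: allylmagnesium bromide, C=CC[Mg]Br
Why: Lactone half-reduction followed by Grignard addition to the ring-opened α-alkoxide aldehyde under the Cram cyclic (chelate) model, where allyl enters from the methyl side of the five-membered magnesium chelate and gives the 3S carbinol; the terminal allyl group is kept as a masked prenyl unit that is inert to electrophilic halogen.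

Step 6
Reactants: 10 (2S,3S)-2-[(1S,6R)-6-hydroxy-4-methylcyclohex-3-en-1-yl]hex-5-ene-2,3-diol
Product: 11 (2S,3S)-2-[(1S,2R,4R,5R)-5-bromo-4-chloro-2-hydroxy-4-methylcyclohexyl]hex-5-ene-2,3-diol
Conditions: VO(Oi-Pr)3 (10 mol %), t-BuOOH, 2,6-lutidinium bromide (slow addition), 2,6-lutidinium chloride, 4 Å sieves, CH2Cl2, −30 °C, dark
Reagents that add atoms: 2,6-lutidinium bromide, Cc1cccc(C)[nH+]1.[Br-]; 2,6-lutidinium chloride, Cc1cccc(C)[nH+]1.[Cl-]
Why: Proposed new method: an alkoxide-directed, haloperoxidase-like bromochlorination in which the ring hydroxyl and the tertiary hydroxyl of 10 bind the vanadyl centre as a chelating dialkoxide on one ring face, the bound alkyl peroxide oxidises bromide to a vanadium-bound hypobromite that hands Br+ to that same face of the trisubstituted alkene, and external chloride opens the bromonium anti at the tertiary carbon (Markovnikov), setting ring C5 (R, Br cis to the hydroxyl) and C4 (R, Cl trans) against the innate diaxial preference; the hydroxyls cannot reach the opposite face, so bromonium formed on the wrong face is drained as cyclic ethers and not as bromochloride; the closest known chemistry is hydroxyl-directed VO(acac)2/t-BuOOH epoxidation of homoallylic alcohols, vanadium-bromoperoxidase-type oxidative bromination and alkoxide-directed titanium-mediated bromochlorination of allylic alcohols.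

Step 7
Reactants: 11 (2S,3S)-2-[(1S,2R,4R,5R)-5-bromo-4-chloro-2-hydroxy-4-methylcyclohexyl]hex-5-ene-2,3-diol
Product: 12 (2S,3S)-2-[(1S,2R,4R,5R)-5-bromo-4-chloro-2-hydroxy-4-methylcyclohexyl]-2-hydroxyhex-5-en-3-yl acetate
Conditions: Ac2O, pyridine, CH2Cl2, 0 °C
Reagents that add atoms: acetic anhydride, CC(=O)OC(C)=O
Why: Sterically controlled acylation in which only the side-chain secondary hydroxyl reacts, because the ring hydroxyl is axial, syn-diaxial to the ring methyl and flanked by the quaternary side chain, and the remaining hydroxyl is tertiary.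

Step 8
Reactants: 12 (2S,3S)-2-[(1S,2R,4R,5R)-5-bromo-4-chloro-2-hydroxy-4-methylcyclohexyl]-2-hydroxyhex-5-en-3-yl acetate
Product: 13 (2S,3S)-2-[(1S,2R,4R,5R)-5-bromo-4-chloro-2-hydroxy-4-methylcyclohexyl]-2-hydroxy-6-methylhept-5-en-3-yl acetate
Conditions: 2-methylbut-2-ene, second-generation Grubbs catalyst (H2IMes)(PCy3)Cl2Ru=CHPh (5 mol %), CH2Cl2, 40 °C
Reagents that add atoms: 2-methylbut-2-ene, CC=C(C)C
Why: Olefin cross-metathesis of the terminal alkene with 2-methylbut-2-ene turns allyl into prenyl with loss of propene, tolerating alkyl halides, the ester and free hydroxyls and touching no stereocenter.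

Step 9
Reactants: 13 (2S,3S)-2-[(1S,2R,4R,5R)-5-bromo-4-chloro-2-hydroxy-4-methylcyclohexyl]-2-hydroxy-6-methylhept-5-en-3-yl acetate
Product: 14 (2S,3S,5S)-5-bromo-2-[(1S,2R,4R,5R)-5-bromo-4-chloro-2-hydroxy-4-methylcyclohexyl]-2,6,6-trimethyloxan-3-yl acetate
Conditions: TBCO, MeNO2, 0 to 23 °C
Reagents that add atoms: 2,4,4,6-tetrabromocyclohexa-2,5-dien-1-one (TBCO), BrC1=CC(Br)(Br)C=C(Br)C1=O
Why: Bromonium-induced 6-endo etherification (bromoetherification) of the only remaining alkene, in which the tertiary hydroxyl attacks the dimethyl-substituted carbon (Markovnikov) through a chair transition state with the cyclohexyl group equatorial, placing bromine equatorial and setting the new C–Br centre as S.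

**Compound list**
1 | 3-methylphenol (m-cresol) | Cc1cccc(O)c1 | starting material
2 | tert-butyl(dimethyl)(3-methylphenoxy)silane | Cc1cccc(O[Si](C)(C)C(C)(C)C)c1 | intermediate
3 | tert-butyl(dimethyl)[(5-methylcyclohexa-1,4-dien-1-yl)oxy]silane | CC1=CCC=C(O[Si](C)(C)C(C)(C)C)C1 | intermediate
4 | methyl pyruvate (methyl 2-oxopropanoate) | COC(=O)C(C)=O | starting material
5 | methyl (2S)-2-[(tert-butyldimethylsilyl)oxy]-2-[(1R)-4-methyl-6-oxocyclohex-3-en-1-yl]propanoate | COC(=O)[C@@](C)(O[Si](C)(C)C(C)(C)C)[C@H]1CC=C(C)CC1=O | intermediate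
6 | methyl (2S)-2-[(tert-butyldimethylsilyl)oxy]-2-[(1S,6R)-6-hydroxy-4-methylcyclohex-3-en-1-yl]propanoate (cis-hydroxy ester, not isolated) | COC(=O)[C@@](C)(O[Si](C)(C)C(C)(C)C)[C@H]1CC=C(C)C[C@H]1O | intermediate
7 | (3S,3aS,7aR)-3-[(tert-butyldimethylsilyl)oxy]-3,6-dimethyl-3a,4,7,7a-tetrahydro-1-benzofuran-2(3H)-one (silyl lactone, not isolated) | C[C@@]1(O[Si](C)(C)C(C)(C)C)C(=O)O[C@@H]2CC(C)=CC[C@H]12 | intermediate
8 | (3S,3aS,7aR)-3-hydroxy-3,6-dimethyl-3a,4,7,7a-tetrahydro-1-benzofuran-2(3H)-one (cis-fused lactone, OH on the concave face) | C[C@@]1(O)C(=O)O[C@@H]2CC(C)=CC[C@H]12 | intermediate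
9 | (3S,3aS,7aR)-3,6-dimethyl-2,3,3a,4,7,7a-hexahydro-1-benzofuran-2,3-diol (lactol, both anomers, not isolated) | C[C@@]1(O)C(O)O[C@@H]2CC(C)=CC[C@H]12 | intermediate
10 | (2S,3S)-2-[(1S,6R)-6-hydroxy-4-methylcyclohex-3-en-1-yl]hex-5-ene-2,3-diol | C=CC[C@H](O)[C@@](C)(O)[C@H]1CC=C(C)C[C@H]1O | intermediate
11 | (2S,3S)-2-[(1S,2R,4R,5R)-5-bromo-4-chloro-2-hydroxy-4-methylcyclohexyl]hex-5-ene-2,3-diol | C=CC[C@H](O)[C@@](C)(O)[C@H]1C[C@@H](Br)[C@](C)(Cl)C[C@H]1O | intermediate
12 | (2S,3S)-2-[(1S,2R,4R,5R)-5-bromo-4-chloro-2-hydroxy-4-methylcyclohexyl]-2-hydroxyhex-5-en-3-yl acetate | C=CC[C@H](OC(C)=O)[C@@](C)(O)[C@H]1C[C@@H](Br)[C@](C)(Cl)C[C@H]1O | intermediate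
13 | (2S,3S)-2-[(1S,2R,4R,5R)-5-bromo-4-chloro-2-hydroxy-4-methylcyclohexyl]-2-hydroxy-6-methylhept-5-en-3-yl acetate | CC(C)=CC[C@H](OC(C)=O)[C@@](C)(O)[C@H]1C[C@@H](Br)[C@](C)(Cl)C[C@H]1O | intermediate
14 | (2S,3S,5S)-5-bromo-2-[(1S,2R,4R,5R)-5-bromo-4-chloro-2-hydroxy-4-methylcyclohexyl]-2,6,6-trimethyloxan-3-yl acetate (CNP0166766.1) | CC(=O)O[C@H]1C[C@H](Br)C(C)(C)O[C@@]1(C)[C@H]1C[C@@H](Br)[C@](C)(Cl)C[C@H]1O | target

**Step count and risks**

Total steps: 9. Longest linear sequence: 9 (from m-cresol; methyl pyruvate is bought).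

The three steps most likely to fail:

Step 6 (the proposed directed bromochlorination). It can fail through halogen transfer that escapes the vanadium centre, which gives the innate diaxial isomer or cyclic ethers. It can also fail through competing directed epoxidation, or through chloride attack at the secondary carbon. That last regioisomer (diaxial, tertiary bromide) would still converge on 11 on warming, through the known diaxial-to-diequatorial 1,2-halogen interchange of vicinal bromochlorides. The fallback uses only known chemistry, sets out from lactone 8 and returns at 11. Epoxidation of 8 with mCPBA from the convex face gives the epoxy lactone F5. HBr opens it anti, putting bromide on the lactone-side face, to give the bromohydrin F6. SOCl2/pyridine then makes the hydroxyl leave with bromine participation, and chloride opens the bromonium at the tertiary carbon to give the bromochloro lactone F7. The step-5 operation (i-Bu2AlH, then allylMgBr) then passes through the bromochloro lactol F8 to 11.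

Step 3 (anti aldol). The anti/syn ratio, the enantioselectivity and the catalyst turnover are uncertain for a ketone-derived cyclic tert-butyldimethylsilyl enol ether. The fallback sets out from 3 and returns at 8, and it no longer asks the aldol to set the quaternary carbinol. The same Sn(OTf)2–pybox catalyst with ethyl glyoxylate gives the silyl ether F1, in which only the ring α-carbon matters. LiBH(s-Bu)3 gives the cis-hydroxy ester F2, and HF·pyridine gives the hydroxy lactone F3. Dess–Martin periodinane gives the keto lactone F4. MeMgBr/CeCl3 then adds to the ketone from the convex face of the cis-fused bicycle, which puts methyl on the convex face and hydroxyl on the concave face, that is, 8.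

Step 9 (bromoetherification). The 5-exo oxolane, the epimer at the C–Br carbon and a modest yield are the usual problems with this cyclisation. The fallback sets out from 13 and returns at 14. Hg(OCOCF3)2 in MeNO2 followed by aqueous KBr gives the 6-endo organomercurial F9 under thermodynamic (Markovnikov) control. Bromodemercuration with Br2/pyridine under light then gives 14, with the equatorial bromide favoured.

**Further compounds**
F1 | step 3 | ethyl 2-[(tert-butyldimethylsilyl)oxy]-2-[(1R)-4-methyl-6-oxocyclohex-3-en-1-yl]acetate (carbinol carbon either configuration) | CCOC(=O)C(O[Si](C)(C)C(C)(C)C)[C@H]1CC=C(C)CC1=O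
F2 | step 3 | ethyl 2-[(tert-butyldimethylsilyl)oxy]-2-[(1S,6R)-6-hydroxy-4-methylcyclohex-3-en-1-yl]acetate | CCOC(=O)C(O[Si](C)(C)C(C)(C)C)[C@H]1CC=C(C)C[C@H]1O
F3 | step 3 | (3aR,7aR)-3-hydroxy-6-methyl-3a,4,7,7a-tetrahydro-1-benzofuran-2(3H)-one (cis-fused, either C3 epimer) | OC1C(=O)O[C@@H]2CC(C)=CC[C@H]12
F4 | step 3 | (3aS,7aR)-6-methyl-3a,4,7,7a-tetrahydro-1-benzofuran-2,3-dione | O=C1C(=O)O[C@@H]2CC(C)=CC[C@H]12
F5 | step 6 | 5,6-epoxide of lactone 8, epoxide oxygen anti to the lactone ring | C[C@@]1(O)C(=O)O[C@@H]2C[C@@]3(C)O[C@H]3C[C@H]12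
F6 | step 6 | (3S,3aS,7aR)-6-bromo-3,5-dihydroxy-3,6-dimethylhexahydro-1-benzofuran-2(3H)-one, 6-Br syn and 5-OH anti to the lactone ring | C[C@@]1(O)C(=O)O[C@@H]2C[C@](C)(Br)[C@@H](O)C[C@H]12
F7 | step 6 | (3S,3aS,7aR)-5-bromo-6-chloro-3-hydroxy-3,6-dimethylhexahydro-1-benzofuran-2(3H)-one, 5-Br syn and 6-Cl anti to the lactone ring | C[C@@]1(O)C(=O)O[C@@H]2C[C@@](C)(Cl)[C@H](Br)C[C@H]12
F8 | step 6 | lactol of F7 (5-bromo-6-chloro-3,6-dimethyloctahydro-1-benzofuran-2,3-diol, both anomers) | C[C@@]1(O)C(O)O[C@@H]2C[C@@](C)(Cl)[C@H](Br)C[C@H]12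
F9 | step 9 | (2S,3S,5S)-5-(bromomercurio)-2-[(1S,2R,4R,5R)-5-bromo-4-chloro-2-hydroxy-4-methylcyclohexyl]-2,6,6-trimethyloxan-3-yl acetate | CC(=O)O[C@H]1C[C@H]([Hg]Br)C(C)(C)O[C@@]1(C)[C@H]1C[C@@H](Br)[C@](C)(Cl)C[C@H]1O
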